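## Retrosynthetic overview

1. Eschscholtzxanthin ⇒ (3R,3'R)-zeaxanthin diacetate by a late C4/C4' dehydrogenation that slides all double bonds into the retro positions, as in the plant's presumed last step; no ring is made here.
2. Zeaxanthin diacetate ⇒ two C15 phosphonium salts + the C10 trienedial (double Wittig); C15 salt ⇒ (R)-3-hydroxy-β-ionone + a vinyl unit.
3. Key ring formation: each cyclohexene ring is closed C1→C6 by proton-initiated cation–olefin cyclisation of an acyclic ψ-type C13 hydroxy-trienone, the way lycopene cyclase closes a ψ end. The C3 carbinol is already in place and unprotected, so the ring arrives with its stereocentre.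
4. The two rings are identical: one batch of the C13 ring compound supplies ring A and ring B, and both rings exist before the halves are joined.
5. Acyclic precursor ⇒ (S)-epichlorohydrin (C2–C3–C4 and the only source of chirality) + isopropenyl + acetylide + methyl (carboalumination) + a C4 chloro-enone.

Assumption: all numbered starting materials are bought, including (3E)-4-chlorobut-3-en-2-one as a catalogue item; the step-4 product is used twice in step 7.

## Route

Step 1
Reactants: 1 (S)-epichlorohydrin; 2 isopropenylmagnesium bromide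
Product: 3 (2S)-1-chloro-4-methylpent-4-en-2-ol
Conditions: 2 (1.1 equiv), CuI (5 mol%), THF, −40 → −20 °C; then H2O
Reagents that add atoms: none
Why: Copper-catalysed Grignard opening of an epoxide, in which the alkenyl cuprate formed with CuI attacks the unsubstituted epoxide carbon and leaves the C–Cl and C–O bonds at the stereocentre alone, so the (S) centre of 1 is carried over unchanged as the future C3.

Step 2
Reactants: 3 (2S)-1-chloro-4-methylpent-4-en-2-ol; 4 lithium acetylide–ethylenediamine complex
Product: 6 (4S)-2-methylhept-1-en-6-yn-4-ol, via methallyl oxirane 5 (not isolated)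
Conditions: 4 (3 equiv), DMSO, 5 → 25 °C, 3 h; then H2O
Reagents that add atoms: none
Why: Base-mediated Williamson closure of the chlorohydrin to the terminal epoxide followed by SN2 opening at its CH2 carbon by acetylide (epoxide alkynylation), neither of which touches the carbinol carbon, so (S) is retained.

Step 3
Reactants: 6 (4S)-2-methylhept-1-en-6-yn-4-ol; 7 trimethylaluminium; 8 (3E)-4-chlorobut-3-en-2-one
Product: 10 (3E,5E,8S)-8-hydroxy-6,10-dimethylundeca-3,5,10-trien-2-one, via alkenylalane 9 (not isolated)
Conditions: 7 (3 equiv), Cp2ZrCl2 (0.25 equiv), CH2Cl2, 0 → 23 °C, 12 h; evaporate volatiles; THF, ZnCl2 (1 equiv), Pd(PPh3)4 (5 mol%), 8 (1.2 equiv), 0 → 23 °C; then aq. potassium sodium tartrate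
Reagents that add atoms: none
Why: Negishi zirconium-catalysed carboalumination adds Me and Al syn across the terminal alkyne with Me on the internal carbon, and the resulting (E)-alkenylalane cross-couples under zerovalent palladium and ZnCl2 (Negishi coupling) with the activated vinyl chloride 8 with retention at both alkenes, the alcohol being masked in the flask as its aluminium alkoxide and the 1,1-disubstituted alkene being inert; no stereocentre is made.

Step 4
Reactants: 10 (3E,5E,8S)-8-hydroxy-6,10-dimethylundeca-3,5,10-trien-2-one
Product: 11 (3E)-4-[(4R)-4-hydroxy-2,6,6-trimethylcyclohex-1-en-1-yl]but-3-en-2-one ((R)-3-hydroxy-β-ionone)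
Conditions: TfOH (3 equiv), CH2Cl2/2-nitropropane 4:1 (0.05 M), −40 → −5 °C, 1 h; pour into cold aq. NaHCO3
Reagents that add atoms: none
Why: Proposed new method: Markovnikov protonation of the isopropenyl group gives the tertiary C1 cation, the C5=C6 bond (the only π bond placed for a six-membered ring, and less basic than the isopropenyl group because it is part of the O-protonated dienone) attacks through C6, and the C5 cation loses H6 to give the conjugated β-isomer as the thermodynamic sink, while the C3 hydroxyl, held as an oxonium that is neither allylic nor able to form a five- or six-membered ether and that would have to ionise next to an existing positive charge, is carried through unchanged (S becomes R only by a change of CIP priorities); closest known reaction: the strong-acid cation–olefin cyclisation of pseudoionone to β-ionone, the laboratory counterpart of the ψ-end to β-ring closure of lycopene, here extended to a substrate with a free C3 hydroxyl.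

Step 5
Reactants: 11 (R)-3-hydroxy-β-ionone; 12 vinylmagnesium bromide
Product: 14 (1R)-4-[(1E)-3-acetoxy-3-methylpenta-1,4-dien-1-yl]-3,5,5-trimethylcyclohex-3-en-1-yl acetate (1:1 epimers at the tertiary carbon), via bromomagnesium dialkoxide 13 (not isolated)
Conditions: 12 (2.2 equiv), THF, −20 → 0 °C, 2 h; then Ac2O (5 equiv), DMAP (0.2 equiv), 0 → 23 °C, 6 h; aq. NaHCO3; used crude
Reagents that add atoms: acetic anhydride CC(=O)OC(C)=O
Why: Grignard 1,2-addition to the methyl ketone (the vinyl-β-ionol reaction) after the first equivalent has deprotonated the alcohol, then acylation of both magnesium alkoxides by Ac2O in the same flask; the new tertiary centre forms without control and is destroyed in step 6, and C3 is untouched.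

Step 6
Reactants: 14 the bis-acetate
Product: 15 [(2E,4E)-5-[(4R)-4-acetoxy-2,6,6-trimethylcyclohex-1-en-1-yl]-3-methylpenta-2,4-dien-1-yl]triphenylphosphonium bromide
Conditions: PPh3·HBr (1.05 equiv), CH2Cl2, 0 → 23 °C, 16 h; crystallise from EtOAc/acetone
Reagents that add atoms: triphenylphosphine hydrobromide Br.c1ccc(cc1)P(c1ccccc1)c1ccccc1
Why: SN1'-type phosphonium salt formation (the vinyl-ionol to Wittig-salt reaction), in which HBr ionises the tertiary doubly allylic acetate to a delocalised cation that PPh3 traps at the unhindered chain terminus, while the secondary non-allylic acetate at C3 cannot ionise.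

Step 7
Reactants: 15 the C15 phosphonium bromide (2.2 equiv); 16 (2E,4E,6E)-2,7-dimethylocta-2,4,6-trienedial
Product: 18 (3R,3'R)-zeaxanthin diacetate, via phosphorus ylide 17 (not isolated)
Conditions: 1,2-epoxybutane (solvent and base), 65 °C, sealed, 20 h; then n-heptane, reflux (Z → E); crystallise
Reagents that add atoms: none
Why: Twofold Wittig olefination under epoxide (base-free) conditions, in which bromide opens 1,2-epoxybutane to the alkoxide that forms ylide 17, so the acetates survive, the two new disubstituted double bonds are brought to E by heating, and no stereocentre is touched.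

Step 8
Reactants: 18 (3R,3'R)-zeaxanthin diacetate
Product: 21 (3S,3'S)-eschscholtzxanthin (target), via 4-bromozeaxanthin diacetate 19 (not isolated), via eschscholtzxanthin diacetate 20 (not isolated)
Conditions: NBS (1.05 equiv), acid-free CHCl3, −20 °C, dark, Ar; then 4-ethylmorpholine (3 equiv), −20 → 40 °C; then 5% KOH in MeOH, 23 °C; crystallise the all-E isomer from CH2Cl2/MeOH
Reagents that add atoms: none
Why: NBS dehydrogenation (allylic bromination at C4, ionisation to the fully delocalised polyenyl cation and loss of the proton from C4', a vinylogous E1 elimination that moves all double bonds into the retro positions, as known for zeaxanthin diacetate and for β-carotene) followed by ester saponification; C3 and C3' keep their geometry and are renamed S only because C4 and C4' become sp2.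

## Compound list

1 | (S)-epichlorohydrin, (2S)-2-(chloromethyl)oxirane | ClC[C@@H]1CO1 | starting material
2 | isopropenylmagnesium bromide | C=C(C)[Mg]Br | starting material
3 | (2S)-1-chloro-4-methylpent-4-en-2-ol | C=C(C)C[C@H](O)CCl | intermediate
4 | lithium acetylide–ethylenediamine complex | [Li+].[C-]#C.NCCN | starting material
5 | methallyl oxirane, (2S)-2-(2-methylprop-2-en-1-yl)oxirane | C=C(C)C[C@H]1CO1 | intermediate
6 | (4S)-2-methylhept-1-en-6-yn-4-ol | C=C(C)C[C@H](O)CC#C | intermediate
7 | trimethylaluminium | C[Al](C)C | starting material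
8 | (3E)-4-chlorobut-3-en-2-one | CC(=O)/C=C/Cl | starting material
9 | alkenylalane: O-dimethylaluminium alkoxide of (1E,4S)-1-(dimethylalumanyl)-2,6-dimethylhepta-1,6-dien-4-ol | C=C(C)C[C@H](O[Al](C)C)C/C(C)=C/[Al](C)C | intermediate
10 | (3E,5E,8S)-8-hydroxy-6,10-dimethylundeca-3,5,10-trien-2-one | C=C(C)C[C@H](O)C/C(C)=C/C=C/C(C)=O | intermediate
11 | (R)-3-hydroxy-β-ionone, (3E)-4-[(4R)-4-hydroxy-2,6,6-trimethylcyclohex-1-en-1-yl]but-3-en-2-one | CC(=O)/C=C/C1=C(C)C[C@@H](O)CC1(C)C | intermediate
12 | vinylmagnesium bromide | C=C[Mg]Br | starting material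
13 | bromomagnesium dialkoxide of the vinyl carbinol (epimers at the tertiary carbon) | CC1=C(/C=C/C(C)(O[Mg]Br)C=C)C(C)(C)C[C@H](O[Mg]Br)C1 | intermediate
14 | (1R)-4-[(1E)-3-acetoxy-3-methylpenta-1,4-dien-1-yl]-3,5,5-trimethylcyclohex-3-en-1-yl acetate (epimers at the tertiary carbon) | CC1=C(/C=C/C(C)(OC(C)=O)C=C)C(C)(C)C[C@H](OC(C)=O)C1 | intermediate
15 | [(2E,4E)-5-[(4R)-4-acetoxy-2,6,6-trimethylcyclohex-1-en-1-yl]-3-methylpenta-2,4-dien-1-yl]triphenylphosphonium bromide | CC1=C(/C=C/C(C)=C/C[P+](c2ccccc2)(c2ccccc2)c2ccccc2)C(C)(C)C[C@H](OC(C)=O)C1.[Br-] | intermediate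
16 | (2E,4E,6E)-2,7-dimethylocta-2,4,6-trienedial | O=C/C(C)=C/C=C/C=C(\C)C=O | starting material
17 | phosphorus ylide of 15 | CC1=C(/C=C/C(C)=C/C=P(c2ccccc2)(c2ccccc2)c2ccccc2)C(C)(C)C[C@H](OC(C)=O)C1 | intermediate
18 | (3R,3'R)-zeaxanthin diacetate | CC1=C(/C=C/C(C)=C/C=C/C(C)=C/C=C/C=C(C)/C=C/C=C(C)/C=C/C2=C(C)C[C@@H](OC(C)=O)CC2(C)C)C(C)(C)C[C@H](OC(C)=O)C1 | intermediate
19 | 4-bromozeaxanthin diacetate (both C4 epimers) | CC1=C(/C=C/C(C)=C/C=C/C(C)=C/C=C/C=C(C)/C=C/C=C(C)/C=C/C2=C(C)C[C@@H](OC(C)=O)CC2(C)C)C(C)(C)C[C@H](OC(C)=O)C1Br | intermediate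
20 | (3S,3'S)-eschscholtzxanthin diacetate | CC1=C[C@@H](OC(C)=O)CC(C)(C)\C1=C/C=C(C)/C=C/C=C(C)/C=C/C=C/C(C)=C/C=C/C(C)=C/C=C1/C(C)=C[C@@H](OC(C)=O)CC1(C)C | intermediate
21 | (3S,3'S)-eschscholtzxanthin | CC1=C[C@@H](O)CC(C)(C)\C1=C/C=C(C)/C=C/C=C(C)/C=C/C=C/C(C)=C/C=C/C(C)=C/C=C1/C(C)=C[C@@H](O)CC1(C)C | target

## Step count and risks

Total steps: 8. Longest linear sequence: 8 (the route is fully linear; compound 11 is made once and used twice in step 7).

The three steps most likely to fail:

Step 4, the ring closure on the free alcohol. The C3 oxonium could ionise in any α-isomer that forms, or the hydroxyl could add to the dienone. The fallback replaces the direct closure by a protect–cyclise–release sequence. It sets out from 10, which is acetylated (Ac2O, pyridine, DMAP) to (3E,5E,8S)-8-acetoxy-6,10-dimethylundeca-3,5,10-trien-2-one F1. F1 is cyclised in conc. H2SO4/AcOH at 0 °C, the classical pseudoionone medium in which the ester is inert and electron-withdrawing, to (R)-3-acetoxy-β-ionone F2. K2CO3/MeOH then releases the alcohol and the fallback comes back to the route at 11.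

Step 8, the NBS dehydrogenation. Over-bromination or 3,4-didehydro products would lower the yield. The fallback uses electron-transfer oxidation instead of halogenation. It sets out from 18, which is oxidised with two equivalents of tris(4-bromophenyl)aminium hexachloroantimonate in CH2Cl2 at −40 °C to the delocalised zeaxanthin diacetate dication bis(hexachloroantimonate) F3. Adding 2,6-di-tert-butylpyridine removes the C4 and C4' protons and the fallback comes back to the route at 20, after which the saponification of step 8 gives 21.

Step 3, the tandem carboalumination and coupling. Methyl–aluminium species could add to the ketone of 8 or of 10. The fallback separates the two C–C bond formations and changes the coupling type. It sets out from 6, which undergoes the same carboalumination but is quenched with I2 to give (1E,4S)-1-iodo-2,6-dimethylhepta-1,6-dien-4-ol F4. A Heck reaction of F4 with methyl vinyl ketone (Pd(OAc)2, K2CO3, Bu4NCl, DMF, 40 °C) then gives the dienone and the fallback comes back to the route at 10.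

## Further compounds

F1 | step 4 | (3E,5E,8S)-8-acetoxy-6,10-dimethylundeca-3,5,10-trien-2-one | C=C(C)C[C@H](OC(C)=O)C/C(C)=C/C=C/C(C)=O
F2 | step 4 | (R)-3-acetoxy-β-ionone, (1R)-3,5,5-trimethyl-4-[(1E)-3-oxobut-1-en-1-yl]cyclohex-3-en-1-yl acetate | CC(=O)/C=C/C1=C(C)C[C@@H](OC(C)=O)CC1(C)C
F3 | step 8 | zeaxanthin diacetate dication bis(hexachloroantimonate), one resonance form drawn | C[C+]1C[C@@H](OC(C)=O)CC(C)(C)\C1=C/C=C(C)/C=C/C=C(C)/C=C/C=C/C(C)=C/C=C/C(C)=C/C=C1/[C+](C)C[C@@H](OC(C)=O)CC1(C)C.Cl[Sb-](Cl)(Cl)(Cl)(Cl)Cl.Cl[Sb-](Cl)(Cl)(Cl)(Cl)Cl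
F4 | step 3 | (1E,4S)-1-iodo-2,6-dimethylhepta-1,6-dien-4-ol | C=C(C)C[C@H](O)C/C(C)=C/I
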